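The runs are calculated with made-up constants; the scatter is artificial.

The target is what you are after, and it forms in a chain: the second chain carrier turns substrate into by-product and first chain carrier, then the first chain carrier and dissolved coupling partner give target and return the second chain carrier, while initiator supplies new carriers.

all flasks: gas 87 mM (held)
- theta: substrate 1 M; initiator 2.5 mM; run made earlier
- gamma: substrate 1 M; initiator 3.8 mM; run made earlier
- alpha: substrate 1.5 M; initiator 5 mM; run made earlier
- flask: substrate 1.0 M; initiator 5.0 mM; time 2.5 d

- theta (time / h: target / %): 6.00: 12.4; 15.0: 27.0; 30.0: 47.2; 50.0: 64.7
- gamma (time / h: target / %): 12.0: 26.9; 25.0: 46.4; 40.0: 63.9; 50.0: 71.2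
- alpha (time / h: target / %): 12.0: 28.8; 25.0: 52.3; 40.0: 69.1; 50.0: 75.5

(scatter of a reading: 1 percentage point)

- a species is counted by the substrate in it: one ended chains B counts as two
- at the start none of coupling partner is dissolved
- reactions considered so far: 2 second chain carrier -> ended chains A; gas <-> coupling partner; substrate + second chain carrier -> by-product + first chain carrier; 2 first chain carrier -> ended chains B; coupling partner + first chain carrier -> target + second chain carrier; initiator -> 2 initiating radical; substrate + initiating radical -> capped initiator + first chain carrier

- south: doubling the transfer coefficient of the gas, all else as stated
- north-west: doubling the saturation concentration of gas, all else as stated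

1. target at 2.5 d, in percent of the substrate charged
2. the change that raises the amount of target at 2.5 d, in percent of the substrate charged most ("none" if none brings more than 2 percentage points) (south / north-west / none)
3. amount of target at 2.5 d, in percent of the substrate charged, after north-west

Take minus the logarithm of the unconverted fraction, divide by the time, and scale by the square root of the initiator charge to the flask's charge. Alpha, with the flask's initiator, gives 0.0281 /h at its last reading, and you can test each number against that. An error of 10 per cent in this rate or in the time moves the target by 2.9 percentage points, and the same error in the initiator, entering by its root, by 1.5 points. Gamma, at 1 M, scales to 0.0286 /h, and taking its rate instead of alpha's shifts the target by 0.47 points, less than the scatter of 1 point, so the substrate charge matters little here and the decay reads as pseudo-first-order. Gas matters little, because the flask's initial demand of 28.1 mM/h is less than the 36.0 mM/h alpha averaged up to its first reading.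

With theta at 0.0295 /h, the mean is 0.0287 /h, the scaled fractional rate, and my reckoning gives 82.1% at 2.5 d, the same after north-west, and I expect neither change to bring more than 2 points.

The forecast said 82%, none and 82.3%, since “Faster transfer or higher saturation therefore changes almost nothing”.

The simulation gives 82.6%, none and 82.6%, with coupling partner at 95.4% of saturation after 0.250 d.

    2 second chain carrier → ended chains A (k = 1.50 × 10⁹ /M/s)
    gas ⇌ coupling partner, rate k2*(csat - [coupling partner]) (kL = 6.19 /h)
    substrate + second chain carrier → by-product + first chain carrier (k = 3.31 × 10⁷ /M/h)
    2 first chain carrier → ended chains B (k = 8.70 × 10⁶ /M/s)
    coupling partner + first chain carrier → target + second chain carrier (k = 2.66 × 10⁶ /M/s)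
    initiator → 2 initiating radical (k = 8.57 × 10⁻⁴ /h)
    substrate + initiating radical → capped initiator + first chain carrier (k = 4.20 × 10⁵ /M/s)

Read back, the flask's average rate is 0.0291 /h, against 0.0287 /h. For the neighbouring flask with 0.0013 M initiator, the root of the charge scales the rate to 0.0146 /h, which gives 58.4% at 2.5 d, and that flask stands at 59.0%.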